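**Retrosynthetic overview** (target numbering: C1–C2 oxirane, C3 (Cl, Me), C4 (Br), C5H2, C6 (Br), C7 (Cl, Me2))
1. Oxirane (the only ring of the target, closed last): C1–C2 bond by chloromethyllithium addition to α-chloro aldehyde 9 under Cornforth control, then ring closure.
2. C3–Cl / C4–Br: organocatalytic anti-bromochlorination of the E-allylic alcohol 7 (key step, catalyst-controlled).
3. C3=C4: Wittig olefination of β-bromo aldehyde 5 with ylide 4, then ester reduction.
4. C6–Br / C7–Cl (first stereocenter): organocatalytic 5-endo bromoetherification of achiral alcohol 1; the transient oxolane (first ring formed) is opened by BCl3.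

Assumption: the facial sense of (DHQD)2PHAL in step 1 is assigned by analogy and must be confirmed on 3; if it is reversed, the pseudoenantiomeric alkaloid is used. In step 4 the alkaloid is chosen so that the drawn configuration is formed, which must be confirmed on 8.

**Step 1**
Reactants: 1 4-methylpent-3-en-1-ol
Product: 3 (3R)-3-bromo-4-chloro-4-methylpentan-1-ol, via (3R)-3-bromo-2,2-dimethyloxolane 2 (not isolated)
Conditions: (DHQD)2PHAL (hydroquinidine 1,4-phthalazinediyl diether, 10 mol%), NBS (1.05 equiv), CH2Cl2, −60 °C; then BCl3 (2.5 equiv), −78 → −20 °C; H2O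
Reagents that add atoms: N-bromosuccinimide (O=C1CCC(=O)N1Br); boron trichloride (ClB(Cl)Cl)
Why: Proposed new method: the bis-cinchona catalyst hydrogen-bonds the homoallylic OH and relays Br+ from NBS to one face of the trisubstituted olefin, the hydroxyl closes 5-endo at the tertiary carbon (anti addition, sets the C–Br stereocenter), and BCl3 then ionises the tertiary C–O bond with anchimeric help of the anti bromine so that chloride opens the bromonium at the tertiary carbon with the C–Br configuration retained; closest known reaction types are cinchona-alkaloid-catalysed asymmetric 5-endo chloroetherification of aryl homoallylic alcohols and BCl3 cleavage of tertiary alkyl ethers.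

**Step 2**
Reactants: 3 (3R)-3-bromo-4-chloro-4-methylpentan-1-ol; 4 ethyl 2-(triphenylphosphoranylidene)propanoate
Product: 6 ethyl (2E,5R)-5-bromo-6-chloro-2,6-dimethylhept-2-enoate, via (3R)-3-bromo-4-chloro-4-methylpentanal 5 (not isolated)
Conditions: Dess–Martin periodinane (1.1 equiv), CH2Cl2, 0 °C; then 4 (1.5 equiv), 0 °C → rt
Reagents that add atoms: none
Why: Dess–Martin oxidation gives the elimination-prone β-bromo aldehyde, which is trapped in the same flask by the weakly basic stabilised ylide (Wittig olefination); the α-methyl ester ylide gives the E-trisubstituted enoate and C5 is not touched.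

**Step 3**
Reactants: 6 ethyl (2E,5R)-5-bromo-6-chloro-2,6-dimethylhept-2-enoate
Product: 7 (2E,5R)-5-bromo-6-chloro-2,6-dimethylhept-2-en-1-ol
Conditions: i-Bu2AlH (2.3 equiv), CH2Cl2, −78 °C; aq. potassium sodium tartrate (KNaC4H4O6)
Reagents that add atoms: none
Why: 1,2-reduction of the enoate by DIBAL-H at −78 °C gives the allylic alcohol and leaves the secondary bromide, the tertiary chloride and the olefin geometry intact.

**Step 4**
Reactants: 7 (2E,5R)-5-bromo-6-chloro-2,6-dimethylhept-2-en-1-ol
Product: 8 (2R,3S,5R)-3,5-dibromo-2,6-dichloro-2,6-dimethylheptan-1-ol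
Conditions: (DHQ)2PHAL or (DHQD)2PHAL (hydroquinine or hydroquinidine 1,4-phthalazinediyl diether, 10 mol%, the pseudoenantiomer that delivers 2R,3S), NBS (1.1 equiv), LiCl (20 equiv), CF3CH2OH/CH2Cl2 (3:1), −30 °C
Reagents that add atoms: N-bromosuccinimide (O=C1CCC(=O)N1Br); lithium chloride ([Li+].[Cl-])
Why: Proposed new method: the bis-cinchona catalyst binds the allylic OH by hydrogen bonding and transfers Br+ from NBS to one olefin face while chloride (LiCl in CF3CH2OH) adds anti at the tertiary carbon (Markovnikov), so anti addition to the E-olefin gives the (2R,3S) pair under catalyst control independent of the remote C5 centre; closest known reaction types are cinchona-bis-alkaloid-catalysed vicinal dihalogenation of allyl amides and dichlorination of cinnamyl alcohols.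

**Step 5**
Reactants: 8 (2R,3S,5R)-3,5-dibromo-2,6-dichloro-2,6-dimethylheptan-1-ol
Product: 9 (2R,3S,5R)-3,5-dibromo-2,6-dichloro-2,6-dimethylheptanal
Conditions: Dess–Martin periodinane (1.3 equiv), CH2Cl2, 0 °C → rt
Reagents that add atoms: none
Why: Dess–Martin oxidation of the neopentyl-type primary alcohol is mild and non-basic, and the quaternary α-carbon means the α-chloro aldehyde can neither epimerise nor lose HBr by E1cB.

**Step 6**
Reactants: 9 (2R,3S,5R)-3,5-dibromo-2,6-dichloro-2,6-dimethylheptanal
Product: 11 (2R)-2-[(2R,3S,5R)-3,5-dibromo-2,6-dichloro-6-methylheptan-2-yl]oxirane (target), via lithium chlorohydrin alkoxide 10 (not isolated)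
Conditions: ICH2Cl (2.0 equiv), MeLi·LiBr (1.8 equiv), THF/Et2O, −78 °C; then → rt, 12 h
Reagents that add atoms: chloroiodomethane (ClCI)
Why: chloromethyllithium (iodine–lithium exchange in Barbier mode) adds to the aldehyde under Cornforth/polar Felkin–Anh control (C–Cl anti to C=O, attack past the methyl group and away from the C4 chain), which sets C2 as R, and the alkoxide then closes the oxirane by 3-exo-tet displacement of the primary chloride without touching C2.

**Compound list**
1 | 4-methylpent-3-en-1-ol | CC(C)=CCCO | starting material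
2 | (3R)-3-bromo-2,2-dimethyloxolane | CC1(C)[C@H](Br)CCO1 | intermediate (not isolated)
3 | (3R)-3-bromo-4-chloro-4-methylpentan-1-ol | CC(C)(Cl)[C@H](Br)CCO | intermediate
4 | ethyl 2-(triphenylphosphoranylidene)propanoate | CCOC(=O)C(C)=P(c1ccccc1)(c1ccccc1)c1ccccc1 | starting material
5 | (3R)-3-bromo-4-chloro-4-methylpentanal | CC(C)(Cl)[C@H](Br)CC=O | intermediate (not isolated)
6 | ethyl (2E,5R)-5-bromo-6-chloro-2,6-dimethylhept-2-enoate | CC(C)(Cl)[C@H](Br)C/C=C(\C)C(=O)OCC | intermediate
7 | (2E,5R)-5-bromo-6-chloro-2,6-dimethylhept-2-en-1-ol | CC(C)(Cl)[C@H](Br)C/C=C(\C)CO | intermediate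
8 | (2R,3S,5R)-3,5-dibromo-2,6-dichloro-2,6-dimethylheptan-1-ol | CC(C)(Cl)[C@H](Br)C[C@H](Br)[C@](C)(Cl)CO | intermediate
9 | (2R,3S,5R)-3,5-dibromo-2,6-dichloro-2,6-dimethylheptanal | CC(C)(Cl)[C@H](Br)C[C@H](Br)[C@](C)(Cl)C=O | intermediate
10 | lithium (2R,3R,4S,6R)-4,6-dibromo-1,3,7-trichloro-3,7-dimethyloctan-2-olate | CC(C)(Cl)[C@H](Br)C[C@H](Br)[C@](C)(Cl)[C@H]([O-])CCl.[Li+] | intermediate (not isolated)
11 | (2R)-2-[(2R,3S,5R)-3,5-dibromo-2,6-dichloro-6-methylheptan-2-yl]oxirane | CC(C)(Cl)[C@H](Br)C[C@H](Br)[C@](C)(Cl)[C@H]1CO1 | target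

**Total step count:** 6. **Longest linear sequence:** 6 (1 → 3 → 6 → 7 → 8 → 9 → 11).

**Steps most likely to fail and their fallbacks**

Step 1 (proposed new step). The risks are a modest ee on a purely aliphatic olefin, and BCl3 cleaving the primary instead of the tertiary C–O bond. A minor enantiomer of 3 would become a separable diastereomer at 8. The fallback sets out from 1 and comes back at 3. It is the known direct enantioselective bromochlorination of this homoallylic alcohol with NBS and ClTi(OiPr)3 (chloride source and tetravalent-titanium alkoxide template) under a chiral tridentate Schiff-base ligand (salicylaldimine of a 1,1-diaryl amino alcohol, 20 mol%) in hexanes at −20 °C. The alcohol is bound covalently to titanium and chloride is delivered from the metal, so the oxolane detour is avoided and no compound outside the list is made (F0).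

Step 4 (proposed new step). The risks are low face selectivity with a hydrogen-bond-only director, and background bromochlorination. The fallback sets out from 7 and comes back at 8. It changes the mode of stereocontrol from hydrogen bonding to a covalent titanium alkoxide: NBS, ClTi(OiPr)3 and the chiral Schiff-base ligand in hexanes at −20 °C. This is known for trisubstituted allylic alcohols, placing Cl at the tertiary carbon with ligand-controlled face selectivity. No compound outside the list is made (F0).

Step 6. The risks are an insufficient Cornforth preference between the methyl group and the C4 chain at a quaternary α-carbon, and base-induced loss of HBr. The fallback sets out from 9 and comes back at 11, and replaces substrate control by catalyst control. The chloromethyllithium addition is quenched at −78 °C with AcOH to give (3R,4S,6R)-4,6-dibromo-1,3,7-trichloro-3,7-dimethyloctan-2-ol F1 as a mixture of C2 epimers. Dess–Martin oxidation then gives (3R,4S,6R)-4,6-dibromo-1,3,7-trichloro-3,7-dimethyloctan-2-one F2. Corey–Bakshi–Shibata reduction ((S)-2-methyl-CBS-oxazaborolidine, 20 mol%, BH3·SMe2, THF, −20 °C; tertiary alkyl as the large group, CH2Cl as the small group) gives (2R,3R,4S,6R)-4,6-dibromo-1,3,7-trichloro-3,7-dimethyloctan-2-ol F3. Closure with K2CO3 in MeOH at 0 °C gives 11.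

**Further compounds**
F0 | step 1 | none | none
F0 | step 4 | none | none
F1 | step 6 | (3R,4S,6R)-4,6-dibromo-1,3,7-trichloro-3,7-dimethyloctan-2-ol (C2 epimer mixture) | CC(C)(Cl)[C@H](Br)C[C@H](Br)[C@](C)(Cl)C(O)CCl
F2 | step 6 | (3R,4S,6R)-4,6-dibromo-1,3,7-trichloro-3,7-dimethyloctan-2-one | CC(C)(Cl)[C@H](Br)C[C@H](Br)[C@](C)(Cl)C(=O)CCl
F3 | step 6 | (2R,3R,4S,6R)-4,6-dibromo-1,3,7-trichloro-3,7-dimethyloctan-2-ol | CC(C)(Cl)[C@H](Br)C[C@H](Br)[C@](C)(Cl)[C@H](O)CCl
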